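The runs are calculated with constants of no real substance, noise included.

The open intermediate was what I had to time in this flask, and the level of product was what the runs let me reckon.

| flask | starting material | partner | protic impurity | remark | time |
|---|---|---|---|---|---|
| Monday's | 0.020 M | 0.024 M | 5.6 mM | run made earlier |  |
| Thursday's | 0.020 M | 0.024 M | 8.8 mM | run made earlier |  |
| Saturday's | 0.010 M | 0.024 M | 4 mM | run made earlier |  |
| flask | 0.020 M | 0.0240 M | 4.00 mM |  | 6.0 d |

| run | time / d | open intermediate / % | product / % |
|---|---|---|---|
| Monday's | 0.0556 | 30.0 | 1.2 |
| Monday's | 0.167 | 41.7 | 7.1 |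
| Monday's | 0.417 | 20.9 | 20.6 |
| Monday's | 1.04 | 2.1 | 29.3 |
| Monday's | 2.50 | 0 | 30.1 |
| Monday's | 6.00 | 0 | 30.2 |
| Thursday's | 0.0556 | 31.5 | 1.0 |
| Thursday's | 0.167 | 41.8 | 6.4 |
| Thursday's | 0.417 | 22.0 | 17.4 |
| Thursday's | 1.04 | 3.5 | 25.3 |
| Thursday's | 2.50 | 1.5 | 26.0 |
| Thursday's | 6.00 | 1.1 | 26.5 |
| Saturday's | 0.0556 | 30.2 | 0 |
| Saturday's | 0.208 | 37.1 | 11.0 |
| Saturday's | 0.625 | 9.5 | 28.9 |
| Saturday's | 2.08 | 0.4 | 34.3 |
| Saturday's | 6.00 | 0.6 | 34.0 |

(scatter of a reading: 0.5 percentage points)



- the best time, 6.0 d at the latest, for open intermediate
- the amount of open intermediate, in percent of the starting material charged, at that time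
- earliest time at which at least nineteen twentieths of that best amount are there, in d
- latest time at which they still are, in d

I drew the curve from Monday's run. In that run open intermediate climbed up to its first reading at an average of 5.40 d⁻¹ as a fraction of the charge, turned over near the reading 41.7% at 0.167 d, and crossed product near 0.417 d, where the readings were 20.9% and 20.6%. Product in Monday's run then ran into a level.

I reckoned that level from an assumption of my own: each protic impurity costs one partner, and open intermediate splits between product, at a rate proportional to the usable partner remaining, and loss. Let u be the usable partner in equivalents, p the final product as a fraction of the charge, q the remainder, and c the charge. Integrating the split gives ln(u/(u−p)) = s·c·q.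

Monday's run, with u = 0.920, gave s = 28.5 M⁻¹. Thursday's, with u = 0.760, gave 29.2 M⁻¹. Saturday's, with u = 2.00, gave 28.2 M⁻¹. I carried their mean, 28.6 M⁻¹, as the split constant, a selectivity factor per unit of usable partner.

For this flask u = 1.00, and one correcting step from Monday's level gave product at 32.2%.

The forecast put the peak at 0.16 d with 42%, inside a window from 0.112 d to 0.218 d. It held that the flask should look like Monday's run, “perhaps with slightly faster decay”.

The flask peaked at 0.137 d with 41.5%, and held the asked share of that from 0.0963 d to 0.189 d.

    open intermediate + second intermediate → product (k = 4.80 M⁻¹ h⁻¹)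
    partner → second intermediate (k = 0.510 h⁻¹)
    partner + protic impurity → quenched reagent (k = 190 M⁻¹ h⁻¹)
    open intermediate → decomposed reagent (k = 0.150 h⁻¹)
    starting material ⇌ open intermediate (K = 3.60, k = 0.350 h⁻¹)

The amount stood within the forecast's tolerance, but the peak in this flask came earlier than forecast. At 0.0540 d open intermediate in this flask was being made 3.33 times faster than used up, each step taken net, and the step between starting material and open intermediate, both ways together, had a relaxation half-life of 0.0646 d, half of the best time. Product in this flask ended at 31.9%, against my 32.2%. In a neighbour flask with 0.060 M of partner, u = 2.80, and the same s, with one correcting step from a fraction 0.5, gave product at 58.9%. That neighbour flask, when computed, ended with 57.1% of product.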